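The runs were computed with made-up constants, noise included.

Watch one ratio as the flask runs: target found over starting material used up, taken at the late readings. The two earlier runs differ from each other and from the five new flasks in partner and time.

in all of them: starting material 0.27 M; second substrate 1.35 M
- Friday's: partner 0.069 M; run made earlier
- Tuesday's: partner 1.7 M; run made earlier
- zeta: partner 0.150 M; time 12 d
- eta: partner 0.120 M; time 12 d
- gamma: partner 0.300 M; time 12 d
- alpha: partner 2.00 M; time 12 d
- beta: partner 0.486 M; time 12 d

- Friday's (time / d: target / %, starting material / %): 0.333: 6.0, 93.2; 0.833: 9.8, 88.2; 1.67: 8.4, 83.8; 2.50: 9.5, 82.7; 4.00: 9.5, 80.3; 5.00: 8.7, 78.9; 6.00: 8.5, 79.9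
- Tuesday's (time / d: target / %, starting material / %): 0.500: 74.2, 8.4; 0.833: 68.0, 3.4; 1.04: 63.7, 2.0; 1.67: 52.1, 2.4; 2.50: 43.6, 1.2; 4.00: 39.6, 2.1; 6.00: 39.5, 1.9

(standard deviation of a reading: 0.5 percentage points)

- ranking by amount of target, in percent of the starting material charged, from high to low, at 12 d (zeta / eta / gamma / alpha / beta)
- the amount of target, in percent of the starting material charged of the flask you put first, at 12 d
- the amount of target, in percent of the starting material charged of the flask you put last, at 12 d



In Tuesday's run the target readings fall from 74.2% at 0.500 d to 39.6% at 4.00 d and then stand at 39.5% at 6.00 d, and with a scatter of 0.5 percentage points on each reading these last two do not tell whether target is still falling slowly. Its last reading has 39.5% target with 1.9% starting material left, so the ratio is 40.3%, which I call the standing share. Friday's last reading gives 42.3%, though Tuesday's run had 24.6 times its partner. The asked time of 12 d lies well past these last readings, so I reckon target as the standing share, itself a reading with that scatter, times the starting material used.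

Two extremes can be done in the head. With partner in plenty, as in alpha, starting material goes as it did on Tuesday and target is about 40.3%. With partner as limiting reagent, as in eta at 0.120 M against 0.27 M of starting material, one starting material per partner would use 44.4% and give 17.9% target. But Friday's last reading shows 0.787 starting material used per partner charged, which brings eta down to 14.1%. The other flasks lie between these, so I rank them by partner.

The forecast gives alpha > beta > gamma > zeta > eta, with 39.7% first and 13.5% last, on the ground of “a fixed equilibrium-like share of about 41% of converted material”.

The flasks give alpha > beta > gamma > zeta > eta, with 38.0% in alpha and 14.8% in eta.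

    starting material + partner ⇌ target (K = 30.0 L mol⁻¹, k = 0.00280 L mol⁻¹ min⁻¹)
    second substrate + partner ⇌ second product (K = 0.680 L mol⁻¹, k = 3.20 × 10⁻⁴ L mol⁻¹ min⁻¹)
    target ⇌ isomer of the product (K = 1.60, k = 4.10 × 10⁻⁴ min⁻¹)

In eta, target turns into isomer of the product with a forward half-life of 1.2 d at 12.0 d, far shorter than the 12 d of the run. Left until 120 d, eta still holds 14.9% target. The standing share gives 39.9% for alpha, with 1.1% starting material left, and 15.4% for eta, with 61.8% left. The neighbour of eta charged with 0.68 M starting material keeps 83.1% of it, so the share gives 6.81%, and that flask holds 6.51% target.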